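**Retrosynthetic overview**
- Feature: the 1,4-dioxane ring C is O1–C2–C3–O4–C4a–C8a, with trimethoxyphenyl ring A on C2 and CH3 on C3. C2 is a benzylic sp3 carbon open to SN2 by oxygen. O4 sits on C4a of benzo ring B (OMe on C5), para to the carbonyl-bearing C7, where an aryl fluoride is labile to SNAr.
- Disconnection 1 (last step): the C7 propenal goes back to a C7 formyl group by a two-carbon Wittig homologation.
- Disconnection 2 (key): C2–O1 and O4–C4a are cut together, giving a cis-aryl(methyl)oxirane and 4-fluoro-3-hydroxy-5-methoxybenzaldehyde. Inversion at C2 and retention at C3 turn the cis-oxirane into the trans-dioxane.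
- Disconnection 3: the oxirane comes from the (Z)-propenylarene, this from the arylpropyne, and this from 5-iodo-1,2,3-trimethoxybenzene and propyne. The fluorophenol comes from C–H borylation/oxidation next to fluorine of acetal-protected 4-fluoro-3-methoxybenzaldehyde.
- Ring order: rings A and B are bought. The oxirane is made in step 3 and consumed in step 7, where ring C, the only new ring of the target, is closed.

Key step: step 7

Remark: benzodioxane locants follow the numbering of the overview (O1 on the aryl-bearing C2); both stereocentres are (R) in either numbering direction.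
Remark: the (S,S) antipode of the Mn(salen)Cl catalyst is chosen by analogy with its known sense of induction on indene and cis-β-methylstyrene (benzylic carbon S); both antipodes are commercial.

**Step 1**
Reactants: 1 5-iodo-1,2,3-trimethoxybenzene; 2 propyne
Product: 3 1,2,3-trimethoxy-5-(prop-1-yn-1-yl)benzene
Conditions: PdCl2(PPh3)2 (2 mol %), CuI (4 mol %), Et3N, propyne (ca. 1 M in THF, 2 equiv), sealed flask, rt
Reagents that add atoms: none
Why: Sonogashira coupling; the aryl iodide adds oxidatively to zerovalent palladium at room temperature, so the volatile alkyne stays in solution and its copper acetylide transmetallates cleanly.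

**Step 2**
Reactants: 3 1,2,3-trimethoxy-5-(prop-1-yn-1-yl)benzene
Product: 4 (Z)-1,2,3-trimethoxy-5-(prop-1-en-1-yl)benzene
Conditions: H2 (1 atm), Pd/CaCO3 poisoned with Pb(OAc)2, quinoline, EtOAc, rt, stopped after 1 equiv H2
Reagents that add atoms: none
Why: Lindlar semihydrogenation; syn delivery of hydrogen on the poisoned palladium surface should give the (Z)-alkene, which is released before over-reduction or Z/E isomerisation.

**Step 3**
Reactants: 4 (Z)-1,2,3-trimethoxy-5-(prop-1-en-1-yl)benzene
Product: 5 (2R,3S)-2-methyl-3-(3,4,5-trimethoxyphenyl)oxirane (cis)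
Conditions: (S,S)-Mn(salen)Cl (4 mol %; salen = N,N'-bis(3,5-di-tert-butylsalicylidene)cyclohexane-1,2-diaminate), 4-phenylpyridine N-oxide (20 mol %), aq NaOCl (pH 11.3, Na2HPO4), CH2Cl2, 0 °C; Et3N-deactivated silica
Reagents that add atoms: sodium hypochlorite, [Na+].[O-]Cl
Why: Jacobsen–Katsuki epoxidation; conjugated cis-disubstituted aryl alkenes are the best substrate class for the oxo-manganese salen species, and side-on approach past the (S,S)-diamine backbone should deliver oxygen to the face that makes the benzylic carbon (S) and the methyl-bearing carbon (R).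

**Step 4**
Reactants: 6 4-fluoro-3-methoxybenzaldehyde
Product: 7 2-(4-fluoro-3-methoxyphenyl)-1,3-dioxolane
Conditions: ethylene glycol (3 equiv), p-TsOH·H2O (cat.), toluene, reflux, Dean–Stark
Reagents that add atoms: ethylene glycol, OCCO
Why: acid-catalysed acetalisation with azeotropic removal of water masks the formyl group, which the boron hydride formed in the next step would otherwise reduce.

**Step 5**
Reactants: 7 2-(4-fluoro-3-methoxyphenyl)-1,3-dioxolane
Product: 9 5-(1,3-dioxolan-2-yl)-2-fluoro-3-methoxyphenol, via aryl pinacol boronate 8 (not isolated)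
Conditions: [Ir(OMe)(cod)]2 (1.5 mol %), 4,4'-di-tert-butyl-2,2'-bipyridine (3 mol %), B2pin2 (1.0 equiv), THF, 70 °C; then 30 % H2O2, aq NaOH, 0 °C → rt; NH4Cl work-up
Reagents that add atoms: bis(pinacolato)diboron, CC1(C)OB(OC1(C)C)B1OC(C)(C)C(C)(C)O1 (boryl group of 8); hydrogen peroxide, OO (phenol oxygen of 9)
Why: iridium-catalysed aromatic C–H borylation is sterically governed, so the C–H between OMe and the dioxolane and the C–H ortho to the dioxolane stay untouched, only the C–H whose sole ortho neighbour is the small, acidifying fluorine reacts, and alkaline peroxide then turns C–B into C–O at the same carbon.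

**Step 6**
Reactants: 9 5-(1,3-dioxolan-2-yl)-2-fluoro-3-methoxyphenol
Product: 10 4-fluoro-3-hydroxy-5-methoxybenzaldehyde
Conditions: 1 M HCl, THF, rt
Reagents that add atoms: water, O
Why: acid-catalysed acetal hydrolysis; aryl fluoride, methyl ether and phenol are inert to dilute acid.

**Step 7**
Reactants: 5 (2R,3S)-2-methyl-3-(3,4,5-trimethoxyphenyl)oxirane; 10 4-fluoro-3-hydroxy-5-methoxybenzaldehyde
Product: 12 (2R,3R)-5-methoxy-3-methyl-2-(3,4,5-trimethoxyphenyl)-2,3-dihydro-1,4-benzodioxine-7-carbaldehyde, via (1R,2R)-hydroxy ether alkoxide 11 (not isolated)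
Conditions: Cs2CO3 (1.5 equiv), 5 (1.3 equiv), 4 Å MS, DMSO, 100 °C, N2
Reagents that add atoms: none
Why: Cs2CO3 turns 10 into its caesium phenoxide, which attacks the benzylic oxirane carbon of 5 anti to the C–O bond (SN2, forms C2–O1) and releases the secondary alkoxide 11; this adds to the fluorine-bearing carbon, the para formyl group takes up the charge of the Meisenheimer adduct, and loss of fluoride forms O4–C4a. The closest known reaction type is the base-mediated tandem opening of epoxides by 2-halophenols followed by intramolecular O-arylation to 1,4-benzodioxanes, together with SNAr etherification of 4-fluorobenzaldehydes. Ring C is closed by the intramolecular addition–elimination through a six-membered transition state (6-exo attack on C4a), not by the epoxide opening. C2 becomes (R) by inversion of the (S)-benzylic carbon of 5, and C3 keeps the (R) configuration of the methyl-bearing carbon because its C–O bond is never broken, so the cis-oxirane maps onto the trans-dioxane. The step needs attack at the benzylic rather than the equally substituted methyl-bearing carbon, which conjugative stabilisation of the SN2 transition state by ring A should secure, while basic conditions free of Lewis acid keep the opening away from an ionised pathway that would erode the inversion. Chemoselectivity is built in: the ortho O− switches the C–F bond of the free phenoxide off towards SNAr so that self-condensation is slow, O-alkylation switches it on, and C8a, meta to the formyl group, offers no path for a Smiles-type aryl migration.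

**Step 8**
Reactants: 12 (2R,3R)-5-methoxy-3-methyl-2-(3,4,5-trimethoxyphenyl)-2,3-dihydro-1,4-benzodioxine-7-carbaldehyde
Product: 13 (E)-3-[(2R,3R)-5-methoxy-3-methyl-2-(3,4,5-trimethoxyphenyl)-2,3-dihydro-1,4-benzodioxin-7-yl]prop-2-enal (target)
Conditions: Ph3P=CHCHO (1.15 equiv), toluene, 90 °C
Reagents that add atoms: (triphenylphosphoranylidene)acetaldehyde, O=CC=P(c1ccccc1)(c1ccccc1)c1ccccc1
Why: Wittig olefination with a stabilised ylide should give the (E)-enal, the neutral conditions leave C2 and C3 untouched, and a near-stoichiometric charge of ylide limits a second homologation.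

**Compound list**
1 | 5-iodo-1,2,3-trimethoxybenzene | COc1cc(I)cc(OC)c1OC | starting material
2 | propyne | CC#C | starting material
3 | 1,2,3-trimethoxy-5-(prop-1-yn-1-yl)benzene | CC#Cc1cc(OC)c(OC)c(OC)c1 | intermediate
4 | (Z)-1,2,3-trimethoxy-5-(prop-1-en-1-yl)benzene | C/C=C\c1cc(OC)c(OC)c(OC)c1 | intermediate
5 | (2R,3S)-2-methyl-3-(3,4,5-trimethoxyphenyl)oxirane | C[C@H]1O[C@H]1c2cc(OC)c(OC)c(OC)c2 | intermediate
6 | 4-fluoro-3-methoxybenzaldehyde | COc1cc(C=O)ccc1F | starting material
7 | 2-(4-fluoro-3-methoxyphenyl)-1,3-dioxolane | COc1cc(C2OCCO2)ccc1F | intermediate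
8 | 2-[5-(1,3-dioxolan-2-yl)-2-fluoro-3-methoxyphenyl]-4,4,5,5-tetramethyl-1,3,2-dioxaborolane | COc1cc(C2OCCO2)cc(B3OC(C)(C)C(C)(C)O3)c1F | intermediate
9 | 5-(1,3-dioxolan-2-yl)-2-fluoro-3-methoxyphenol | COc1cc(C2OCCO2)cc(O)c1F | intermediate
10 | 4-fluoro-3-hydroxy-5-methoxybenzaldehyde | COc1cc(C=O)cc(O)c1F | intermediate
11 | 4-fluoro-3-{[(1R,2R)-2-hydroxy-1-(3,4,5-trimethoxyphenyl)propyl]oxy}-5-methoxybenzaldehyde (present as its caesium alkoxide) | COc1cc([C@@H](Oc2cc(C=O)cc(OC)c2F)[C@@H](C)O)cc(OC)c1OC | intermediate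
12 | (2R,3R)-5-methoxy-3-methyl-2-(3,4,5-trimethoxyphenyl)-2,3-dihydro-1,4-benzodioxine-7-carbaldehyde | COc1cc([C@H]2Oc3cc(C=O)cc(OC)c3O[C@@H]2C)cc(OC)c1OC | intermediate
13 | (E)-3-[(2R,3R)-5-methoxy-3-methyl-2-(3,4,5-trimethoxyphenyl)-2,3-dihydro-1,4-benzodioxin-7-yl]prop-2-enal | COc1cc([C@H]2Oc3cc(/C=C/C=O)cc(OC)c3O[C@@H]2C)cc(OC)c1OC | target

**Total step count:** 8.
**Longest linear sequence:** 5 steps (1→2→3→7→8 or 4→5→6→7→8).

**Steps most likely to fail**

**Step 7.**
- What may go wrong: the phenoxide may attack the methyl-bearing oxirane carbon, which would place ring A next to O4. The opening may be too slow to outrun self-condensation of the fluorophenoxide. Partial ionisation at the benzylic carbon may erode the inversion.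
- The fallback sets out from 5 and 10 and returns at 12. It reverses the order of the two C–O bonds and makes C2–O1 last, under acid.
- Acid-catalysed methanolysis of 5 (camphorsulfonic acid cat., MeOH, 0 °C) is reliably benzylic. It should give (1R,2R)-1-methoxy-1-(3,4,5-trimethoxyphenyl)propan-2-ol F1 with the C–O bond at the methyl-bearing carbon untouched.
- Compound 10 is protected (MOMCl, iPr2NEt, CH2Cl2) as 4-fluoro-3-methoxy-5-(methoxymethoxy)benzaldehyde F2.
- The preformed sodium alkoxide of F1 (NaH, THF–DMF, 0 → 50 °C) displaces the fluoride of F2 in an intermolecular SNAr. This forms O4–C4a with retention at C3 and gives 3-methoxy-5-(methoxymethoxy)-4-{[(1R,2R)-1-methoxy-1-(3,4,5-trimethoxyphenyl)propan-2-yl]oxy}benzaldehyde F3.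
- Aqueous HCl in THF removes the MOM group to give 3-hydroxy-5-methoxy-4-{[(1R,2R)-1-methoxy-1-(3,4,5-trimethoxyphenyl)propan-2-yl]oxy}benzaldehyde F4.
- BF3·OEt2 in CH2Cl2 then ionises the benzylic methyl ether and the neighbouring phenol traps the cation, closing ring C as the more stable trans isomer 12.
- C2 is set here by the C3 stereocentre under thermodynamic control, so the benzylic configuration of F1 does not matter.

**Step 3.**
- What may go wrong: rotation in the radical intermediate may leak cis- into trans-epoxide. Facial selectivity may be incomplete. Hypochlorite may chlorinate ring A, and the oxirane may open under acid on silica. A small shortfall in enantiomeric purity could be made up by crystallising 12.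
- The fallback sets out from 1 and 10 and returns at 11, which is closed to 12 with Cs2CO3 in DMSO as in step 7. The oxirane is given up, C3 is taken from the chiral pool, and the inversion at C2 is done by a Mitsunobu reaction.
- Methyl (R)-lactate is silylated (TBSCl, imidazole, DMF) to methyl (R)-2-[(tert-butyldimethylsilyl)oxy]propanoate F5. This is reduced (DIBAL-H, CH2Cl2, −78 °C) to (R)-2-[(tert-butyldimethylsilyl)oxy]propanal F6.
- Iodine–magnesium exchange on 1 (iPrMgCl·LiCl, THF, 0 °C) gives (3,4,5-trimethoxyphenyl)magnesium chloride F7.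
- F7 adds to F6 at −78 °C under Felkin–Anh control to give the anti alcohol (1S,2R)-2-[(tert-butyldimethylsilyl)oxy]-1-(3,4,5-trimethoxyphenyl)propan-1-ol F8. The minor syn epimer is removed by chromatography.
- Mitsunobu etherification of F8 with 10 (PPh3, DIAD, toluene, 0 °C) inverts the benzylic carbon. It gives 3-{[(1R,2R)-2-[(tert-butyldimethylsilyl)oxy]-1-(3,4,5-trimethoxyphenyl)propyl]oxy}-4-fluoro-5-methoxybenzaldehyde F9.
- TBAF in THF frees 11.

**Step 8.**
- What may go wrong: the product enal is more electrophilic than 12 and may be olefinated a second time, and the electron-rich aldehyde may convert slowly.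
- The fallback sets out from 12 and returns at 13 by a redox detour in which no aldehyde is present while the olefinating reagent is.
- Horner–Wadsworth–Emmons reaction (triethyl phosphonoacetate, LiCl, DBU, MeCN, rt) gives ethyl (E)-3-[(2R,3R)-5-methoxy-3-methyl-2-(3,4,5-trimethoxyphenyl)-2,3-dihydro-1,4-benzodioxin-7-yl]prop-2-enoate F10.
- DIBAL-H (CH2Cl2, −78 °C) gives (E)-3-[(2R,3R)-5-methoxy-3-methyl-2-(3,4,5-trimethoxyphenyl)-2,3-dihydro-1,4-benzodioxin-7-yl]prop-2-en-1-ol F11.
- MnO2 (CH2Cl2, rt) oxidises the allylic alcohol to 13.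

**Further compounds**
F1 | step 7 | (1R,2R)-1-methoxy-1-(3,4,5-trimethoxyphenyl)propan-2-ol | COc1cc([C@@H](OC)[C@@H](C)O)cc(OC)c1OC
F2 | step 7 | 4-fluoro-3-methoxy-5-(methoxymethoxy)benzaldehyde | COCOc1cc(C=O)cc(OC)c1F
F3 | step 7 | 3-methoxy-5-(methoxymethoxy)-4-{[(1R,2R)-1-methoxy-1-(3,4,5-trimethoxyphenyl)propan-2-yl]oxy}benzaldehyde | COc1cc([C@@H](OC)[C@@H](C)Oc2c(OC)cc(C=O)cc2OCOC)cc(OC)c1OC
F4 | step 7 | 3-hydroxy-5-methoxy-4-{[(1R,2R)-1-methoxy-1-(3,4,5-trimethoxyphenyl)propan-2-yl]oxy}benzaldehyde | COc1cc([C@@H](OC)[C@@H](C)Oc2c(OC)cc(C=O)cc2O)cc(OC)c1OC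
F5 | step 3 | methyl (R)-2-[(tert-butyldimethylsilyl)oxy]propanoate | C[C@@H](O[Si](C)(C)C(C)(C)C)C(=O)OC
F6 | step 3 | (R)-2-[(tert-butyldimethylsilyl)oxy]propanal | C[C@@H](O[Si](C)(C)C(C)(C)C)C=O
F7 | step 3 | (3,4,5-trimethoxyphenyl)magnesium chloride | COc1cc([Mg]Cl)cc(OC)c1OC
F8 | step 3 | (1S,2R)-2-[(tert-butyldimethylsilyl)oxy]-1-(3,4,5-trimethoxyphenyl)propan-1-ol | COc1cc([C@H](O)[C@@H](C)O[Si](C)(C)C(C)(C)C)cc(OC)c1OC
F9 | step 3 | 3-{[(1R,2R)-2-[(tert-butyldimethylsilyl)oxy]-1-(3,4,5-trimethoxyphenyl)propyl]oxy}-4-fluoro-5-methoxybenzaldehyde | COc1cc([C@@H](Oc2cc(C=O)cc(OC)c2F)[C@@H](C)O[Si](C)(C)C(C)(C)C)cc(OC)c1OC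
F10 | step 8 | ethyl (E)-3-[(2R,3R)-5-methoxy-3-methyl-2-(3,4,5-trimethoxyphenyl)-2,3-dihydro-1,4-benzodioxin-7-yl]prop-2-enoate | COc1cc([C@H]2Oc3cc(/C=C/C(=O)OCC)cc(OC)c3O[C@@H]2C)cc(OC)c1OC
F11 | step 8 | (E)-3-[(2R,3R)-5-methoxy-3-methyl-2-(3,4,5-trimethoxyphenyl)-2,3-dihydro-1,4-benzodioxin-7-yl]prop-2-en-1-ol | COc1cc([C@H]2Oc3cc(/C=C/CO)cc(OC)c3O[C@@H]2C)cc(OC)c1OC
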